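## The problem

The target is a dibenzylbutyrolactone in which each benzyl ring carries a further arylpropanoid unit joined through an aryl–C8 bond ortho to a phenol oxygen. On the α-benzyl ring (ring C) this unit is an open 1-aryl-propane-1,3-diol chain (C7–C9, ring D on C7). On the β-benzyl ring (ring B) the same unit is closed to a trans-2-aryl-3-hydroxymethyl-2,3-dihydrobenzofuran (ring A on C2).

The SMILES is read as 7S,8S in the diol chain (anti), 2R,3S in the coumaran (trans) and 3S,4S in the lactone (trans, antipodal to the usual natural lactone series). These six stereocentres form three clusters. Within a cluster one centre can steer the other: C7 steers C8 through a chelate, coumaran C3 steers C2 through trans ring closure, and lactone C4 steers C3 through trans alkylation. No cluster can steer another, so each needs its own source of absolute configuration.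

The fragile groups dictate a neutral, non-reductive end game. The p-hydroxybenzylic alcohol at C7 sits next to the free ring C phenol and closes to a second coumaran with acid or forms a quinone methide with base and heat. The benzylic C–O bonds are at risk under hydrogenolysis.

Ring C carries OMe (C3), OH (C4) and C8 (C5) on three neighbouring carbons, with only hydrogen on C6. C4 and C5 can therefore be the two carbons of an aryne flanked by OMe: a carbon nucleophile enters at C5 and the carbanion left at C4 becomes the phenol. Ring B shows the same triad (OMe on C7, oxygen on C7a, C3 on C3a), and coumaran C3 has the same spatial arrangement as C8 of the open wing. Closing the furan ring at C7 with inversion turns the anti diol into the trans coumaran, so one aryne adduct can supply both wings.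

## Retrosynthesis

**27 from 26.** The four phenols and three alcohols are released last from the hexasilyl ether 26 with buffered fluoride. Benzyl ethers would require hydrogenolysis next to two benzylic C–O bonds, and acetal protection would require acid in the presence of the open wing. An all-silyl scheme needs one neutral operation.

**26 from 20 and 24.** The bond between the lactone α-carbon and the ring C benzylic CH2 is cut, giving the β-substituted lactone 20 and the benzylic bromide 24. Cutting at the β-benzyl bond instead would leave no simple way to set C4. Here the C4 substituent sends the electrophile to the opposite face and the trans lactone results. The cut halves the molecule and keeps the two wings apart until the end, so they never have to be told apart.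

**20 from 15.** The lactone is opened to the succinate half-ester 18, which comes from the itaconate half-ester 17 and thus from aldehyde 15 by Stobbe condensation. C4 is too far from the coumaran centres to be controlled by them, so a catalyst must set it. The Stobbe route reaches the lactone in three operations from an aldehyde; an auxiliary-based alkylation would need five. The forward reactions must tolerate an aryl silyl ether, which is why the condensation is run with an amide base at low temperature.

**15 and 24 from 12.** Both wings are traced to triol 12.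
- For the coumaran wing the C2–O bond is cut: 15 comes from 14, and 14 from 12 by acid-induced closure of the phenol onto the benzylic C7 position (via 13), which also unmasks the aldehyde.
- For the open wing the same triol is silylated (21), the acetal is converted to the aldehyde 22, then to alcohol 23 and bromide 24.

Using 12 twice replaces two unrelated syntheses by one. The C7 configuration is kept in one wing and deliberately given up in the other.

**12 from 4 and 6 (key disconnection).** Triol 12 is the reduction product of the α-aryl-β-hydroxy ester 11. In 11 the C5–C8 bond and the C4–O bond are cut together. This gives the (S)-β-hydroxy ester 4 as its dianion 7 and the aryne 8, made from bromoarene 6. The adduct 9 is borylated (10) and oxidised. An aldol route to 11 would need a ring C arylacetic acid that takes several steps and an anti-selective auxiliary reaction. The aryne cut uses a one-step bromoarene, makes the C–C and C–O bonds in one flask and lets C7 set C8.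

**4 from 1, and 6 from 5.** Ester 4 comes from β-keto ester 3 by asymmetric hydrogenation. Keto ester 3 comes from the silylated methyl vanillate 2 and tert-butyl acetate, and 2 from methyl vanillate 1. Acetal 6 is made from commercial 3-bromo-5-methoxybenzaldehyde 5.

## Roads not taken

**Alternative 1:** The coumaran is cut at C3–C3a and traced to the flavanone A2. Oxidative rearrangement with PhI(OH)OTs in HC(OMe)3 and acid shifts the ring B carbon from the carbonyl carbon to C3 and contracts the pyranone to the benzofuran ester A1.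
- Merits: the migration gives the trans ester reliably, C2 is carried over from the flavanone, and the aryl bromide in A1 is a ready handle. The reaction type is established on simple flavanones, which is more than can be said for the aryne step.
- Weak points for this target: A2 must first be made enantiopure. The guaiacyl ring must be deactivated as a mesylate to survive the iodane. The aryl bromide needs an sp2–sp3 coupling to carry the lactone. The open wing with C7 and C8 is left entirely unsolved.
- Comparison: A1 is the lower-risk route to one wing. The chosen plan sets against it that one intermediate (12) serves both wings, and that C8 and coumaran C3 come from the same controlled step.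

**Alternative 2:** Both C7–aryl bonds are cut at once. The dialdehyde A4 takes up two equivalents of the aryl Grignard reagent A5 to give the bis-anti diol A3.
- Merits: it exploits the same wing symmetry in a single late operation, and every step is a known reaction type. In both respects it is at least as good as the chosen plan.
- Weak points: A4 has two α-aryl aldehyde centres that epimerise easily under basic organometallic conditions. Felkin-type selectivity would have to be high at two sites at once. The lactone carbonyl competes for the Grignard reagent. The two wings of A3 must afterwards be told apart so that only one closes.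
- Comparison: the chosen plan sets C7 by catalytic hydrogenation and C8 by chelate control on a non-epimerisable dianion, and never has to differentiate the wings.

**Alternative 3:** The lactone is cut at O–CH2 and traced to the cyclobutanone A7. A chiral BINOL-derived phosphoric acid with aqueous H2O2 would insert oxygen next to one diastereotopic CH2 and give lactone A6.
- Merits: one catalytic step sets lactone C4, against three steps (9–11) in the chosen plan. In step economy for the lactone this road is better.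
- Weak points: enantioselectivity of such Baeyer–Villiger reactions is usually lower for 3-benzyl than for 3-aryl cyclobutanones. A7 still needs the complete coumaran, which has to come from elsewhere.
- Comparison: A6 addresses the easiest of the three stereochemical problems. The chosen plan spends its key step on the two diarylpropanoid units and uses a hydrogenation class with high, predictable selectivity for the lactone.

Key step: step 5

Remark on the chemistry: LiTMP is lithium 2,2,6,6-tetramethylpiperidide and LDA is lithium diisopropylamide, both used as preformed solutions. Ring letters and the locants C7–C9 are those of the first section.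

## Steps

Step 1
Reactants: 1 methyl vanillate (methyl 4-hydroxy-3-methoxybenzoate)
Product: 2 methyl 3-methoxy-4-(triisopropylsilyloxy)benzoate
Conditions: TIPSCl, imidazole, DMF, rt
Reagents that add atoms: triisopropylsilyl chloride, CC(C)[Si](Cl)(C(C)C)C(C)C
Why: Standard phenol silylation; the bulky aryl silyl ether should withstand the amide bases, hydrides and dilute acid used later and leaves with fluoride at the end.

Step 2
Reactants: 2 methyl 3-methoxy-4-(triisopropylsilyloxy)benzoate
Product: 3 tert-butyl 3-[3-methoxy-4-(triisopropylsilyloxy)phenyl]-3-oxopropanoate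
Conditions: t-BuOAc, LDA (2.5 eq each), THF, −78 → 0 °C
Reagents that add atoms: tert-butyl acetate, CC(=O)OC(C)(C)C
Why: Crossed Claisen condensation of a non-enolisable aryl ester with excess lithium tert-butyl acetate; the product is protected in the flask as its enolate. The tert-butyl ester is wanted for the key step.

Step 3
Reactants: 3 tert-butyl 3-[3-methoxy-4-(triisopropylsilyloxy)phenyl]-3-oxopropanoate
Product: 4 tert-butyl (S)-3-hydroxy-3-[3-methoxy-4-(triisopropylsilyloxy)phenyl]propanoate
Conditions: [RuCl(benzene)((R)-binap)]Cl (0.5 mol%), H2 (50 atm), EtOH, 40 °C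
Reagents that add atoms: none
Why: Noyori hydrogenation of a β-keto ester; the (R)-BINAP–Ru chelate delivers hydrogen to the same ketone face as in acetoacetates, which for an aryl ketone is the S descriptor at C7. Neutral ethanol and moderate temperature are chosen so that the p-silyloxybenzylic alcohol is not solvolysed.

Step 4
Reactants: 5 3-bromo-5-methoxybenzaldehyde
Product: 6 2-(3-bromo-5-methoxyphenyl)-1,3-dioxolane
Conditions: HOCH2CH2OH, p-TsOH (cat.), toluene, reflux, Dean–Stark
Reagents that add atoms: ethylene glycol, OCCO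
Why: Acetalisation; the dioxolane masks the future benzylic carbon, is inert to LiTMP and is only a weak director of lithiation.

Step 5
Reactants: 4 tert-butyl (S)-3-hydroxy-3-[3-methoxy-4-(triisopropylsilyloxy)phenyl]propanoate; 6 2-(3-bromo-5-methoxyphenyl)-1,3-dioxolane
Product: 11 tert-butyl (2R,3S)-2-[5-(1,3-dioxolan-2-yl)-2-hydroxy-3-methoxyphenyl]-3-hydroxy-3-[3-methoxy-4-(triisopropylsilyloxy)phenyl]propanoate, via dilithium dianion 7 (not isolated), via aryne 8 (not isolated), via aryllithium adduct 9 (not isolated), via dimethyl arylboronate 10 (not isolated)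
Conditions: 4 (1.1 eq), LiTMP (2.2 eq), THF, −78 → −30 °C; 6 (1.0 eq), then LiTMP (1.05 eq) added slowly, −78 → −50 °C; B(OMe)3 (4 eq), −78 → 0 °C; pH 7 phosphate buffer, 30% H2O2, 0 °C
Reagents that add atoms: hydrogen peroxide, OO
Why: Proposed new method: LiTMP removes the proton between OMe and Br of 6, loss of LiBr gives aryne 8, and the enolate carbon of the chelated dianion 7 adds to the aryne carbon remote from OMe, so that adduct 9 carries lithium between OMe and the new chain; B(OMe)3 turns it into boronate 10 and buffered H2O2 oxidises the C–B bond to the phenol. The closest known reaction types are the α-arylation of ester enolates by arynes generated from haloarenes with LiTMP, the Fráter–Seebach anti-alkylation of β-hydroxy ester dianions, and the borylation–oxidation of aryllithiums formed by aryne carbolithiation. No ring is closed. The new stereocentre C8 is controlled by C7: in the six-membered lithium chelate of 7 the aryl group on C7 screens one enolate face and the aryne is taken up on the other, which should give the anti (2R,3S) ester. Regioselectivity rests on the inductive effect of OMe on the aryne (attack at the distal carbon, carbanion next to oxygen) and on the attacked carbon having only hydrogen as its other neighbour; lithiation of 6 elsewhere is disfavoured because only the C–H between OMe and Br is flanked by two acidifying groups. The step needs the aryllithium to outlive proton transfer from the newly acidic C8–H and from the amine, and needs C8 not to be enolised by remaining base. The tert-butyl ester (no attack on the carbonyl, hindered C8–H), LiTMP as the only base and added slowly in near-stoichiometric amount at −78 °C, chelation of the aryllithium by OMe and the C7 alkoxide, and immediate trapping by a small borate in excess are chosen to secure this.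

Step 6
Reactants: 11 tert-butyl (2R,3S)-2-[5-(1,3-dioxolan-2-yl)-2-hydroxy-3-methoxyphenyl]-3-hydroxy-3-[3-methoxy-4-(triisopropylsilyloxy)phenyl]propanoate
Product: 12 (1S,2S)-2-[5-(1,3-dioxolan-2-yl)-2-hydroxy-3-methoxyphenyl]-1-[3-methoxy-4-(triisopropylsilyloxy)phenyl]propane-1,3-diol
Conditions: LiAlH4 (4 eq), THF, 0 °C → rt; aq. KNaC4H4O6
Reagents that add atoms: none
Why: Hydride reduction of the ester to the primary alcohol; acetal and aryl silyl ether are inert. The neutral tartrate work-up avoids acid-triggered ring closure of the triol, which is divided between steps 7 and 12.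

Step 7
Reactants: 12 (1S,2S)-2-[5-(1,3-dioxolan-2-yl)-2-hydroxy-3-methoxyphenyl]-1-[3-methoxy-4-(triisopropylsilyloxy)phenyl]propane-1,3-diol
Product: 14 (2R,3S)-3-(hydroxymethyl)-7-methoxy-2-[3-methoxy-4-(triisopropylsilyloxy)phenyl]-2,3-dihydrobenzofuran-5-carbaldehyde, via coumaran acetal 13 (not isolated)
Conditions: camphorsulfonic acid (0.1 eq), CH2Cl2, 0 °C → rt; then 1 M HCl, THF, rt
Reagents that add atoms: water, O
Why: Acid ionises the p-silyloxybenzylic C7–OH and the ortho phenol captures the cation in a 5-exo closure, the classical ring closure of 2-(2-hydroxyaryl)-1-arylpropane-1,3-diols to phenylcoumarans. C3 keeps the configuration set in step 5 and C2 settles trans to it under reversible ionisation, so the C7 configuration is given up on purpose. Aqueous acid then hydrolyses the dioxolane to the aldehyde.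

Step 8
Reactants: 14 (2R,3S)-3-(hydroxymethyl)-7-methoxy-2-[3-methoxy-4-(triisopropylsilyloxy)phenyl]-2,3-dihydrobenzofuran-5-carbaldehyde
Product: 15 (2R,3S)-7-methoxy-2-[3-methoxy-4-(triisopropylsilyloxy)phenyl]-3-[(triisopropylsilyloxy)methyl]-2,3-dihydrobenzofuran-5-carbaldehyde
Conditions: TIPSCl, imidazole, DMF, rt
Reagents that add atoms: triisopropylsilyl chloride, CC(C)[Si](Cl)(C(C)C)C(C)C
Why: Silylation of the primary alcohol; a TIPS ether is chosen because it survives the base of step 9 and the brief acidification of step 11.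

Step 9
Reactants: 15 (2R,3S)-7-methoxy-2-[3-methoxy-4-(triisopropylsilyloxy)phenyl]-3-[(triisopropylsilyloxy)methyl]-2,3-dihydrobenzofuran-5-carbaldehyde
Product: 17 (E)-3-(methoxycarbonyl)-4-{(2R,3S)-7-methoxy-2-[3-methoxy-4-(triisopropylsilyloxy)phenyl]-3-[(triisopropylsilyloxy)methyl]-2,3-dihydrobenzofuran-5-yl}but-3-enoic acid, via paraconate lactone 16 (not isolated)
Conditions: dimethyl succinate, LDA (1.3 eq each), THF, −78 °C; 15; then LDA (1.2 eq), −78 → 0 °C; aq. citric acid
Reagents that add atoms: dimethyl succinate, COC(=O)CCC(=O)OC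
Why: Stobbe condensation: aldol addition of the succinate enolate, lactonisation to 16 and base-induced E1cB ring opening give the half-ester. Running it with an amide base at low temperature keeps free alkoxide away from the aryl silyl ether; E/Z mixtures are acceptable for step 10.

Step 10
Reactants: 17 (E)-3-(methoxycarbonyl)-4-{(2R,3S)-7-methoxy-2-[3-methoxy-4-(triisopropylsilyloxy)phenyl]-3-[(triisopropylsilyloxy)methyl]-2,3-dihydrobenzofuran-5-yl}but-3-enoic acid
Product: 18 (S)-3-(methoxycarbonyl)-4-{(2R,3S)-7-methoxy-2-[3-methoxy-4-(triisopropylsilyloxy)phenyl]-3-[(triisopropylsilyloxy)methyl]-2,3-dihydrobenzofuran-5-yl}butanoic acid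
Conditions: [Rh(cod)((R,R)-Et-DuPHOS)]BF4 (1 mol%; ligand 1,2-bis(2,5-diethylphospholano)benzene), NaOMe (0.1 eq), H2 (6 atm), MeOH, rt
Reagents that add atoms: none
Why: Rh–bisphospholane asymmetric hydrogenation of a Stobbe-derived itaconate half-ester, with the carboxylate as second binding site. The (S,S) ligand is the one that gives (R)-2-alkylsuccinates, so the (R,R) ligand is chosen for the S centre, which becomes C4 of the lactone.

Step 11
Reactants: 18 (S)-3-(methoxycarbonyl)-4-{(2R,3S)-7-methoxy-2-[3-methoxy-4-(triisopropylsilyloxy)phenyl]-3-[(triisopropylsilyloxy)methyl]-2,3-dihydrobenzofuran-5-yl}butanoic acid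
Product: 20 (S)-4-({(2R,3S)-7-methoxy-2-[3-methoxy-4-(triisopropylsilyloxy)phenyl]-3-[(triisopropylsilyloxy)methyl]-2,3-dihydrobenzofuran-5-yl}methyl)dihydrofuran-2(3H)-one, via hydroxy acid 19 (not isolated)
Conditions: KOH (1 eq), EtOH; CaCl2, NaBH4, 0 °C → rt; then 1 M HCl to pH 2, rt
Reagents that add atoms: none
Why: Ca(BH4)2 reduces the methyl ester but not the carboxylate salt, and acidification closes the γ-lactone; this is the usual way from benzylsuccinate half-esters to β-benzylbutyrolactones and does not touch the stereocentre.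

Step 12
Reactants: 12 (1S,2S)-2-[5-(1,3-dioxolan-2-yl)-2-hydroxy-3-methoxyphenyl]-1-[3-methoxy-4-(triisopropylsilyloxy)phenyl]propane-1,3-diol
Product: 21 2-{4-(tert-butyldimethylsilyloxy)-3-[(1S,2S)-1,3-bis(tert-butyldimethylsilyloxy)-1-(3-methoxy-4-(triisopropylsilyloxy)phenyl)propan-2-yl]-5-methoxyphenyl}-1,3-dioxolane
Conditions: TBSOTf (4 eq), 2,6-lutidine (6 eq), CH2Cl2, −78 → −20 °C
Reagents that add atoms: tert-butyldimethylsilyl triflate, CC(C)(C)[Si](C)(C)OS(=O)(=O)C(F)(F)F
Why: Silyl triflate with a hindered pyridine silylates the phenol, the primary and the benzylic hydroxyl at low temperature, where buffered silyl transfer should outrun ionisation at C7. Any acetal opened by the silyl triflate only anticipates step 13.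

Step 13
Reactants: 21 2-{4-(tert-butyldimethylsilyloxy)-3-[(1S,2S)-1,3-bis(tert-butyldimethylsilyloxy)-1-(3-methoxy-4-(triisopropylsilyloxy)phenyl)propan-2-yl]-5-methoxyphenyl}-1,3-dioxolane
Product: 22 4-(tert-butyldimethylsilyloxy)-3-[(1S,2S)-1,3-bis(tert-butyldimethylsilyloxy)-1-(3-methoxy-4-(triisopropylsilyloxy)phenyl)propan-2-yl]-5-methoxybenzaldehyde
Conditions: pyridinium p-toluenesulfonate (cat.), acetone–H2O (10:1), rt
Reagents that add atoms: water, O
Why: Mild acid-catalysed acetal hydrolysis; the aryl dioxolane, activated by the para silyloxy group, should be far more labile than the TBS ethers under these conditions.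

Step 14
Reactants: 22 4-(tert-butyldimethylsilyloxy)-3-[(1S,2S)-1,3-bis(tert-butyldimethylsilyloxy)-1-(3-methoxy-4-(triisopropylsilyloxy)phenyl)propan-2-yl]-5-methoxybenzaldehyde
Product: 23 {4-(tert-butyldimethylsilyloxy)-3-[(1S,2S)-1,3-bis(tert-butyldimethylsilyloxy)-1-(3-methoxy-4-(triisopropylsilyloxy)phenyl)propan-2-yl]-5-methoxyphenyl}methanol
Conditions: i-Bu2AlH, CH2Cl2, −78 °C
Reagents that add atoms: none
Why: Aldehyde reduction with a non-nucleophilic hydride, preferred to NaBH4 in methanol so that no alkoxide attacks the aryl silyl ether para to the formyl group.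

Step 15
Reactants: 23 {4-(tert-butyldimethylsilyloxy)-3-[(1S,2S)-1,3-bis(tert-butyldimethylsilyloxy)-1-(3-methoxy-4-(triisopropylsilyloxy)phenyl)propan-2-yl]-5-methoxyphenyl}methanol
Product: 24 [4-(bromomethyl)-2-[(1S,2S)-1,3-bis(tert-butyldimethylsilyloxy)-1-(3-methoxy-4-(triisopropylsilyloxy)phenyl)propan-2-yl]-6-methoxyphenoxy](tert-butyl)dimethylsilane
Conditions: CBr4, PPh3, CH2Cl2, 0 °C; used at once
Reagents that add atoms: carbon tetrabromide, BrC(Br)(Br)Br
Why: Appel bromination of a benzylic alcohol under neutral conditions; 4-silyloxy-3-methoxybenzyl bromides are usable electrophiles if not stored.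

Step 16
Reactants: 20 (S)-4-({(2R,3S)-7-methoxy-2-[3-methoxy-4-(triisopropylsilyloxy)phenyl]-3-[(triisopropylsilyloxy)methyl]-2,3-dihydrobenzofuran-5-yl}methyl)dihydrofuran-2(3H)-one; 24 [4-(bromomethyl)-2-[(1S,2S)-1,3-bis(tert-butyldimethylsilyloxy)-1-(3-methoxy-4-(triisopropylsilyloxy)phenyl)propan-2-yl]-6-methoxyphenoxy](tert-butyl)dimethylsilane
Product: 26 (3S,4S)-3-{4-(tert-butyldimethylsilyloxy)-3-[(1S,2S)-1,3-bis(tert-butyldimethylsilyloxy)-1-(3-methoxy-4-(triisopropylsilyloxy)phenyl)propan-2-yl]-5-methoxybenzyl}-4-({(2R,3S)-7-methoxy-2-[3-methoxy-4-(triisopropylsilyloxy)phenyl]-3-[(triisopropylsilyloxy)methyl]-2,3-dihydrobenzofuran-5-yl}methyl)dihydrofuran-2(3H)-one, via lithium enolate 25 (not isolated)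
Conditions: LiN(SiMe3)2 (1.1 eq), THF, −78 °C; 24, DMPU, −78 → −20 °C
Reagents that add atoms: none
Why: Alkylation of the lithium enolate of a β-substituted γ-butyrolactone with a benzylic bromide, the standard construction of dibenzylbutyrolactones. The electrophile enters anti to the C4 substituent, so the new centre C3 is S and the lactone is trans.

Step 17
Reactants: 26 (3S,4S)-3-{4-(tert-butyldimethylsilyloxy)-3-[(1S,2S)-1,3-bis(tert-butyldimethylsilyloxy)-1-(3-methoxy-4-(triisopropylsilyloxy)phenyl)propan-2-yl]-5-methoxybenzyl}-4-({(2R,3S)-7-methoxy-2-[3-methoxy-4-(triisopropylsilyloxy)phenyl]-3-[(triisopropylsilyloxy)methyl]-2,3-dihydrobenzofuran-5-yl}methyl)dihydrofuran-2(3H)-one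
Product: 27 (3S,4S)-3-{4-hydroxy-3-[(1S,2S)-1,3-dihydroxy-1-(4-hydroxy-3-methoxyphenyl)propan-2-yl]-5-methoxybenzyl}-4-({(2R,3S)-2-(4-hydroxy-3-methoxyphenyl)-3-(hydroxymethyl)-7-methoxy-2,3-dihydrobenzofuran-5-yl}methyl)dihydrofuran-2(3H)-one (CNP0186558.3)
Conditions: Bu4NF–AcOH (1:1, 9 eq), THF, 0 → 35 °C
Reagents that add atoms: none
Why: Fluoride cleaves all six silyl ethers. Acetic acid keeps the medium near neutral, so that neither phenoxide-driven quinone methide formation nor acid-driven closure of the open wing should occur, and no stereocentre is touched.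

## Compound list

1 | methyl vanillate (methyl 4-hydroxy-3-methoxybenzoate) | COC(=O)c1ccc(O)c(OC)c1 | starting material
2 | methyl 3-methoxy-4-(triisopropylsilyloxy)benzoate | COC(=O)c1ccc(O[Si](C(C)C)(C(C)C)C(C)C)c(OC)c1 | intermediate
3 | tert-butyl 3-[3-methoxy-4-(triisopropylsilyloxy)phenyl]-3-oxopropanoate | CC(C)(C)OC(=O)CC(=O)c1ccc(O[Si](C(C)C)(C(C)C)C(C)C)c(OC)c1 | intermediate
4 | tert-butyl (S)-3-hydroxy-3-[3-methoxy-4-(triisopropylsilyloxy)phenyl]propanoate | CC(C)(C)OC(=O)C[C@H](O)c1ccc(O[Si](C(C)C)(C(C)C)C(C)C)c(OC)c1 | intermediate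
5 | 3-bromo-5-methoxybenzaldehyde | COc1cc(Br)cc(C=O)c1 | starting material
6 | 2-(3-bromo-5-methoxyphenyl)-1,3-dioxolane | COc1cc(Br)cc(C2OCCO2)c1 | intermediate
7 | dilithium dianion of 4 (lithium alkoxide and O-lithium ester enolate, chelated) | CC(C)(C)O/C(O[Li])=C/[C@H](O[Li])c1ccc(O[Si](C(C)C)(C(C)C)C(C)C)c(OC)c1 | intermediate
8 | 5-(1,3-dioxolan-2-yl)-3-methoxybenzyne (triple bond between the former C–Br and C–H carbons) | COC1=CC(C2OCCO2)=CC#C1 | intermediate
9 | aryllithium adduct: tert-butyl (2R,3S)-2-[5-(1,3-dioxolan-2-yl)-2-lithio-3-methoxyphenyl]-3-(lithiooxy)-3-[3-methoxy-4-(triisopropylsilyloxy)phenyl]propanoate | COc1cc([C@@H](O[Li])[C@H](C(=O)OC(C)(C)C)c2cc(C3OCCO3)cc(OC)c2[Li])ccc1O[Si](C(C)C)(C(C)C)C(C)C | intermediate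
10 | dimethyl arylboronate of 9 (B(OMe)2 in place of the aryl lithium) | COc1cc([C@@H](O[Li])[C@H](C(=O)OC(C)(C)C)c2cc(C3OCCO3)cc(OC)c2B(OC)OC)ccc1O[Si](C(C)C)(C(C)C)C(C)C | intermediate
11 | tert-butyl (2R,3S)-2-[5-(1,3-dioxolan-2-yl)-2-hydroxy-3-methoxyphenyl]-3-hydroxy-3-[3-methoxy-4-(triisopropylsilyloxy)phenyl]propanoate | COc1cc([C@@H](O)[C@H](C(=O)OC(C)(C)C)c2cc(C3OCCO3)cc(OC)c2O)ccc1O[Si](C(C)C)(C(C)C)C(C)C | intermediate
12 | (1S,2S)-2-[5-(1,3-dioxolan-2-yl)-2-hydroxy-3-methoxyphenyl]-1-[3-methoxy-4-(triisopropylsilyloxy)phenyl]propane-1,3-diol | COc1cc([C@@H](O)[C@H](CO)c2cc(C3OCCO3)cc(OC)c2O)ccc1O[Si](C(C)C)(C(C)C)C(C)C | intermediate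
13 | {(2R,3S)-5-(1,3-dioxolan-2-yl)-7-methoxy-2-[3-methoxy-4-(triisopropylsilyloxy)phenyl]-2,3-dihydrobenzofuran-3-yl}methanol | O1CCOC1c1cc(OC)c2c(c1)[C@@H](CO)[C@H](c1ccc(O[Si](C(C)C)(C(C)C)C(C)C)c(OC)c1)O2 | intermediate
14 | (2R,3S)-3-(hydroxymethyl)-7-methoxy-2-[3-methoxy-4-(triisopropylsilyloxy)phenyl]-2,3-dihydrobenzofuran-5-carbaldehyde | O=Cc1cc(OC)c2c(c1)[C@@H](CO)[C@H](c1ccc(O[Si](C(C)C)(C(C)C)C(C)C)c(OC)c1)O2 | intermediate
15 | (2R,3S)-7-methoxy-2-[3-methoxy-4-(triisopropylsilyloxy)phenyl]-3-[(triisopropylsilyloxy)methyl]-2,3-dihydrobenzofuran-5-carbaldehyde | O=Cc1cc(OC)c2c(c1)[C@@H](CO[Si](C(C)C)(C(C)C)C(C)C)[C@H](c1ccc(O[Si](C(C)C)(C(C)C)C(C)C)c(OC)c1)O2 | intermediate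
16 | methyl 5-oxo-2-aryltetrahydrofuran-3-carboxylate (aryl = the dihydrobenzofuran-5-yl group of 15; mixture at the two new ring carbons) | COC(=O)C3CC(=O)OC3c1cc(OC)c2c(c1)[C@@H](CO[Si](C(C)C)(C(C)C)C(C)C)[C@H](c1ccc(O[Si](C(C)C)(C(C)C)C(C)C)c(OC)c1)O2 | intermediate
17 | (E)-3-(methoxycarbonyl)-4-{(2R,3S)-7-methoxy-2-[3-methoxy-4-(triisopropylsilyloxy)phenyl]-3-[(triisopropylsilyloxy)methyl]-2,3-dihydrobenzofuran-5-yl}but-3-enoic acid | OC(=O)C\C(C(=O)OC)=C/c1cc(OC)c2c(c1)[C@@H](CO[Si](C(C)C)(C(C)C)C(C)C)[C@H](c1ccc(O[Si](C(C)C)(C(C)C)C(C)C)c(OC)c1)O2 | intermediate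
18 | (S)-3-(methoxycarbonyl)-4-{(2R,3S)-7-methoxy-2-[3-methoxy-4-(triisopropylsilyloxy)phenyl]-3-[(triisopropylsilyloxy)methyl]-2,3-dihydrobenzofuran-5-yl}butanoic acid | OC(=O)C[C@H](Cc1cc(OC)c2c(c1)[C@@H](CO[Si](C(C)C)(C(C)C)C(C)C)[C@H](c1ccc(O[Si](C(C)C)(C(C)C)C(C)C)c(OC)c1)O2)C(=O)OC | intermediate
19 | (S)-4-hydroxy-3-(arylmethyl)butanoic acid (aryl as in 18) | OC[C@H](CC(=O)O)Cc1cc(OC)c2c(c1)[C@@H](CO[Si](C(C)C)(C(C)C)C(C)C)[C@H](c1ccc(O[Si](C(C)C)(C(C)C)C(C)C)c(OC)c1)O2 | intermediate
20 | (S)-4-({(2R,3S)-7-methoxy-2-[3-methoxy-4-(triisopropylsilyloxy)phenyl]-3-[(triisopropylsilyloxy)methyl]-2,3-dihydrobenzofuran-5-yl}methyl)dihydrofuran-2(3H)-one | O=C1C[C@H](Cc2cc(OC)c3c(c2)[C@@H](CO[Si](C(C)C)(C(C)C)C(C)C)[C@H](c2ccc(O[Si](C(C)C)(C(C)C)C(C)C)c(OC)c2)O3)CO1 | intermediate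
21 | 2-{4-(tert-butyldimethylsilyloxy)-3-[(1S,2S)-1,3-bis(tert-butyldimethylsilyloxy)-1-(3-methoxy-4-(triisopropylsilyloxy)phenyl)propan-2-yl]-5-methoxyphenyl}-1,3-dioxolane | COc1cc([C@@H](O[Si](C)(C)C(C)(C)C)[C@H](CO[Si](C)(C)C(C)(C)C)c2cc(C3OCCO3)cc(OC)c2O[Si](C)(C)C(C)(C)C)ccc1O[Si](C(C)C)(C(C)C)C(C)C | intermediate
22 | 4-(tert-butyldimethylsilyloxy)-3-[(1S,2S)-1,3-bis(tert-butyldimethylsilyloxy)-1-(3-methoxy-4-(triisopropylsilyloxy)phenyl)propan-2-yl]-5-methoxybenzaldehyde | COc1cc([C@@H](O[Si](C)(C)C(C)(C)C)[C@H](CO[Si](C)(C)C(C)(C)C)c2cc(C=O)cc(OC)c2O[Si](C)(C)C(C)(C)C)ccc1O[Si](C(C)C)(C(C)C)C(C)C | intermediate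
23 | {4-(tert-butyldimethylsilyloxy)-3-[(1S,2S)-1,3-bis(tert-butyldimethylsilyloxy)-1-(3-methoxy-4-(triisopropylsilyloxy)phenyl)propan-2-yl]-5-methoxyphenyl}methanol | COc1cc([C@@H](O[Si](C)(C)C(C)(C)C)[C@H](CO[Si](C)(C)C(C)(C)C)c2cc(CO)cc(OC)c2O[Si](C)(C)C(C)(C)C)ccc1O[Si](C(C)C)(C(C)C)C(C)C | intermediate
24 | benzylic bromide of 23 (CH2Br in place of CH2OH) | COc1cc([C@@H](O[Si](C)(C)C(C)(C)C)[C@H](CO[Si](C)(C)C(C)(C)C)c2cc(CBr)cc(OC)c2O[Si](C)(C)C(C)(C)C)ccc1O[Si](C(C)C)(C(C)C)C(C)C | intermediate
25 | lithium enolate of lactone 20 | [Li]OC1=C[C@H](Cc2cc(OC)c3c(c2)[C@@H](CO[Si](C(C)C)(C(C)C)C(C)C)[C@H](c2ccc(O[Si](C(C)C)(C(C)C)C(C)C)c(OC)c2)O3)CO1 | intermediate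
26 | hexasilyl ether of the target: (3S,4S)-lactone with the (1S,2S) open wing as tris-TBS ether, the (2R,3S) coumaran wing as CH2OTIPS, and both guaiacyl phenols as TIPS ethers | COc1cc([C@@H](O[Si](C)(C)C(C)(C)C)[C@H](CO[Si](C)(C)C(C)(C)C)c2cc(C[C@@H]3C(=O)OC[C@H]3Cc3cc(OC)c4c(c3)[C@@H](CO[Si](C(C)C)(C(C)C)C(C)C)[C@H](c3ccc(O[Si](C(C)C)(C(C)C)C(C)C)c(OC)c3)O4)cc(OC)c2O[Si](C)(C)C(C)(C)C)ccc1O[Si](C(C)C)(C(C)C)C(C)C | intermediate
27 | (3S,4S)-3-{4-hydroxy-3-[(1S,2S)-1,3-dihydroxy-1-(4-hydroxy-3-methoxyphenyl)propan-2-yl]-5-methoxybenzyl}-4-({(2R,3S)-2-(4-hydroxy-3-methoxyphenyl)-3-(hydroxymethyl)-7-methoxy-2,3-dihydrobenzofuran-5-yl}methyl)dihydrofuran-2(3H)-one | COc1cc([C@@H](O)[C@H](CO)c2cc(C[C@@H]3C(=O)OC[C@H]3Cc3cc(OC)c4c(c3)[C@@H](CO)[C@H](c3ccc(O)c(OC)c3)O4)cc(OC)c2O)ccc1O | target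

## Step count and risks

Total step count: 17. Longest linear sequence: 12 steps (1, 2, 3, 5, 6, 7, 8, 9, 10, 11, 16, 17) from methyl vanillate. The open-wing branch (steps 12–15) joins at step 16.

**Step 5 (key step).**
- What may go wrong: quenching of the aryllithium by proton transfer, from the C8–H of another adduct molecule or from the amine, before borylation. This would give the arylated ester without the phenol oxygen. Enolisation of the α-aryl ester by remaining base would lose the C8 configuration on reprotonation. The aryne could also be consumed by amide nitrogen or by the adduct itself.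
- Fallback (sets out from 6, returns at 12): the oxygen is put on ring C first and the C7–C8 bond is made by an auxiliary-controlled aldol reaction. Bromoarene 6 is lithiated between OMe and Br with LDA in the presence of B(Oi-Pr)3 (in situ trapping, THF, −78 °C) and the boronate is oxidised with buffered H2O2 to 2-bromo-4-(1,3-dioxolan-2-yl)-6-methoxyphenol F1. This is allylated (allyl bromide, K2CO3, DMF) to 2-[4-(allyloxy)-3-bromo-5-methoxyphenyl]-1,3-dioxolane F2. Pd-catalysed coupling of F2 with the zinc enolate made from (S)-4-benzyl-3-(bromoacetyl)oxazolidin-2-one and zinc (Pd(dba)2, Q-phos, THF) gives (S)-3-{2-[2-(allyloxy)-5-(1,3-dioxolan-2-yl)-3-methoxyphenyl]acetyl}-4-benzyloxazolidin-2-one F3. This is combined with 3-methoxy-4-(triisopropylsilyloxy)benzaldehyde F4 (from vanillin, TIPSCl, imidazole) in a MgCl2-catalysed anti-aldol reaction (MgCl2, Et3N, Me3SiCl, EtOAc) to give the O-trimethylsilyl anti-aldol imide F5. C8 is fixed by the benzyl group of the chelated enolate, and the antipodal auxiliary is available if the sense has to be reversed. LiBH4 (THF, MeOH, 0 °C) removes the auxiliary and K2CO3 in MeOH the silyl group, giving (1S,2S)-2-[2-(allyloxy)-5-(1,3-dioxolan-2-yl)-3-methoxyphenyl]-1-[3-methoxy-4-(triisopropylsilyloxy)phenyl]propane-1,3-diol F6. Pd(PPh3)4 with morpholine frees the phenol and the route is rejoined at 12.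

**Step 9 (Stobbe condensation, with step 10 depending on it).**
- What may go wrong: cleavage of the aryl silyl ether by the alkoxide released during the condensation. In the following hydrogenation, face selectivity may be insufficient for so bulky a β-aryl group.
- Fallback (sets out from 15, returns at 20; bypasses steps 9–11): the lactone centre is set by oxazolidinone alkylation. Aldehyde 15 is reduced (NaBH4, THF–EtOH, 0 °C) to {(2R,3S)-7-methoxy-2-[3-methoxy-4-(triisopropylsilyloxy)phenyl]-3-[(triisopropylsilyloxy)methyl]-2,3-dihydrobenzofuran-5-yl}methanol F7 and converted (CBr4, PPh3, CH2Cl2) into the corresponding 5-(bromomethyl)dihydrobenzofuran F8. The sodium enolate of (S)-4-benzyl-3-(4-tert-butoxy-4-oxobutanoyl)oxazolidin-2-one (NaN(SiMe3)2, THF, −78 °C) is alkylated by F8 on the face away from the benzyl group, giving tert-butyl (S)-4-[(S)-4-benzyl-2-oxooxazolidin-3-yl]-3-(arylmethyl)-4-oxobutanoate F9. LiBH4 (THF, H2O, 0 °C) gives tert-butyl (S)-4-hydroxy-3-(arylmethyl)butanoate F10, and p-TsOH (cat.) in toluene at 60 °C closes lactone 20.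

**Step 7 (ring closure to the coumaran).**
- What may go wrong: loss of a proton from the benzylic cation toward a stilbene instead of capture by the phenol, or incomplete equilibration to the trans isomer.
- Fallback (sets out from 11, returns at 13): the closure is moved to the ester stage and made a displacement with inversion. Ester 11 with PPh3 and diisopropyl azodicarboxylate (THF, 0 °C, Mitsunobu reaction) lets the phenol displace the activated C7–OH, giving tert-butyl (2R,3R)-5-(1,3-dioxolan-2-yl)-7-methoxy-2-[3-methoxy-4-(triisopropylsilyloxy)phenyl]-2,3-dihydrobenzofuran-3-carboxylate F11. LiAlH4 reduces the ester to alcohol 13, which aqueous acid converts into 14 as in the second stage of step 7.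

**Step 17 (global desilylation).**
- What may go wrong: incomplete removal of the hindered silyl ethers, or ring closure and quinone methide formation in the open wing once the ring C phenol is free.
- Fallback (sets out from 26, returns at 27): the deprotection is staged so that C7–OH is never exposed to acid beside a free phenol. HF·pyridine in THF–pyridine (0 °C → rt) removes the three alkyl silyl ethers of 26 and leaves the hindered aryl silyl ethers, giving the tris(aryl silyl ether) triol F12. KHF2 in MeOH (rt) then cleaves the three aryl silyl ethers to give 27.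

## Further compounds

F1 | step 5 | 2-bromo-4-(1,3-dioxolan-2-yl)-6-methoxyphenol | COc1cc(C2OCCO2)cc(Br)c1O
F2 | step 5 | 2-[4-(allyloxy)-3-bromo-5-methoxyphenyl]-1,3-dioxolane | COc1cc(C2OCCO2)cc(Br)c1OCC=C
F3 | step 5 | (S)-3-{2-[2-(allyloxy)-5-(1,3-dioxolan-2-yl)-3-methoxyphenyl]acetyl}-4-benzyloxazolidin-2-one | O=C1OC[C@H](Cc2ccccc2)N1C(=O)Cc1cc(C2OCCO2)cc(OC)c1OCC=C
F4 | step 5 | 3-methoxy-4-(triisopropylsilyloxy)benzaldehyde | COc1cc(C=O)ccc1O[Si](C(C)C)(C(C)C)C(C)C
F5 | step 5 | (S)-3-{(2R,3S)-2-[2-(allyloxy)-5-(1,3-dioxolan-2-yl)-3-methoxyphenyl]-3-[3-methoxy-4-(triisopropylsilyloxy)phenyl]-3-(trimethylsilyloxy)propanoyl}-4-benzyloxazolidin-2-one | COc1cc([C@@H](O[Si](C)(C)C)[C@H](C(=O)N2[C@@H](Cc3ccccc3)COC2=O)c2cc(C3OCCO3)cc(OC)c2OCC=C)ccc1O[Si](C(C)C)(C(C)C)C(C)C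
F6 | step 5 | (1S,2S)-2-[2-(allyloxy)-5-(1,3-dioxolan-2-yl)-3-methoxyphenyl]-1-[3-methoxy-4-(triisopropylsilyloxy)phenyl]propane-1,3-diol | COc1cc([C@@H](O)[C@H](CO)c2cc(C3OCCO3)cc(OC)c2OCC=C)ccc1O[Si](C(C)C)(C(C)C)C(C)C
F7 | step 9 | {(2R,3S)-7-methoxy-2-[3-methoxy-4-(triisopropylsilyloxy)phenyl]-3-[(triisopropylsilyloxy)methyl]-2,3-dihydrobenzofuran-5-yl}methanol | OCc1cc(OC)c2c(c1)[C@@H](CO[Si](C(C)C)(C(C)C)C(C)C)[C@H](c1ccc(O[Si](C(C)C)(C(C)C)C(C)C)c(OC)c1)O2
F8 | step 9 | (2R,3S)-5-(bromomethyl)-7-methoxy-2-[3-methoxy-4-(triisopropylsilyloxy)phenyl]-3-[(triisopropylsilyloxy)methyl]-2,3-dihydrobenzofuran | BrCc1cc(OC)c2c(c1)[C@@H](CO[Si](C(C)C)(C(C)C)C(C)C)[C@H](c1ccc(O[Si](C(C)C)(C(C)C)C(C)C)c(OC)c1)O2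
F9 | step 9 | tert-butyl (S)-4-[(S)-4-benzyl-2-oxooxazolidin-3-yl]-3-(arylmethyl)-4-oxobutanoate (aryl = dihydrobenzofuran-5-yl group of F8) | O=C1OC[C@H](Cc2ccccc2)N1C(=O)[C@H](CC(=O)OC(C)(C)C)Cc1cc(OC)c2c(c1)[C@@H](CO[Si](C(C)C)(C(C)C)C(C)C)[C@H](c1ccc(O[Si](C(C)C)(C(C)C)C(C)C)c(OC)c1)O2
F10 | step 9 | tert-butyl (S)-4-hydroxy-3-(arylmethyl)butanoate (aryl as in F9) | OC[C@H](CC(=O)OC(C)(C)C)Cc1cc(OC)c2c(c1)[C@@H](CO[Si](C(C)C)(C(C)C)C(C)C)[C@H](c1ccc(O[Si](C(C)C)(C(C)C)C(C)C)c(OC)c1)O2
F11 | step 7 | tert-butyl (2R,3R)-5-(1,3-dioxolan-2-yl)-7-methoxy-2-[3-methoxy-4-(triisopropylsilyloxy)phenyl]-2,3-dihydrobenzofuran-3-carboxylate | O1CCOC1c1cc(OC)c2c(c1)[C@@H](C(=O)OC(C)(C)C)[C@H](c1ccc(O[Si](C(C)C)(C(C)C)C(C)C)c(OC)c1)O2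
F12 | step 17 | tris(aryl silyl ether) of the target (ring A and ring D phenols as TIPS ethers, ring C phenol as TBS ether, all alcohols free) | COc1cc([C@@H](O)[C@H](CO)c2cc(C[C@@H]3C(=O)OC[C@H]3Cc3cc(OC)c4c(c3)[C@@H](CO)[C@H](c3ccc(O[Si](C(C)C)(C(C)C)C(C)C)c(OC)c3)O4)cc(OC)c2O[Si](C)(C)C(C)(C)C)ccc1O[Si](C(C)C)(C(C)C)C(C)C
A1 | alternative 1 | methyl (2R,3R)-5-bromo-7-methoxy-2-[3-methoxy-4-(methylsulfonyloxy)phenyl]-2,3-dihydrobenzofuran-3-carboxylate | Brc1cc(OC)c2c(c1)[C@@H](C(=O)OC)[C@H](c1ccc(OS(C)(=O)=O)c(OC)c1)O2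
A2 | alternative 1 | (R)-6-bromo-8-methoxy-2-[3-methoxy-4-(methylsulfonyloxy)phenyl]chroman-4-one | O=C1C[C@H](c2ccc(OS(C)(=O)=O)c(OC)c2)Oc2c(OC)cc(Br)cc12
A3 | alternative 2 | bis-anti diol with both wings open (ring B phenol as allyl ether, other hydroxyls as TBS ethers except the two new carbinols) | COc1cc([C@@H](O)[C@H](CO[Si](C)(C)C(C)(C)C)c2cc(C[C@@H]3C(=O)OC[C@H]3Cc3cc(OC)c(OCC=C)c(c3)[C@@H](CO[Si](C)(C)C(C)(C)C)[C@H](O)c3ccc(O[Si](C)(C)C(C)(C)C)c(OC)c3)cc(OC)c2O[Si](C)(C)C(C)(C)C)ccc1O[Si](C(C)C)(C)C
A4 | alternative 2 | dialdehyde: trans-dibenzylbutyrolactone with an α-aryl-β-silyloxypropanal on each benzyl ring | O=C[C@H](CO[Si](C)(C)C(C)(C)C)c1cc(C[C@@H]2C(=O)OC[C@H]2Cc2cc(OC)c(OCC=C)c(c2)[C@@H](CO[Si](C)(C)C(C)(C)C)C=O)cc(OC)c1O[Si](C)(C)C(C)(C)C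
A5 | alternative 2 | 4-(tert-butyldimethylsilyloxy)-3-methoxyphenylmagnesium bromide | COc1cc([Mg]Br)ccc1O[Si](C)(C)C(C)(C)C
A6 | alternative 3 | (S)-4-({(2R,3S)-3-[(tert-butyldimethylsilyloxy)methyl]-2-[4-(tert-butyldimethylsilyloxy)-3-methoxyphenyl]-7-methoxy-2,3-dihydrobenzofuran-5-yl}methyl)dihydrofuran-2(3H)-one | O=C1C[C@H](Cc3cc(OC)c4c(c3)[C@@H](CO[Si](C)(C)C(C)(C)C)[C@H](c3ccc(O[Si](C)(C)C(C)(C)C)c(OC)c3)O4)CO1
A7 | alternative 3 | 3-({(2R,3S)-3-[(tert-butyldimethylsilyloxy)methyl]-2-[4-(tert-butyldimethylsilyloxy)-3-methoxyphenyl]-7-methoxy-2,3-dihydrobenzofuran-5-yl}methyl)cyclobutan-1-one | O=C1CC(Cc3cc(OC)c4c(c3)[C@@H](CO[Si](C)(C)C(C)(C)C)[C@H](c3ccc(O[Si](C)(C)C(C)(C)C)c(OC)c3)O4)C1
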